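**Plan**

1. Numbering and enabling feature: cycloheptanone C1(CH, acetonyl)–C2(=O)–C3(OH)–C12–C11–C10(CH3)–C13(CH, enol-ester arm); cyclohexane C7–C8–C9–C10–C11–C12; pyran C3–C4–O5–C6(CH3)2–C7–C12; arms C13–C14=C15–O and C1–C16–C17(=O)–C18. C10 and C12 are the bridgeheads of a bicyclo[4.3.1]decane (bridges C11, C7–C8–C9 and C3–C2–C1–C13) whose six-membered ring shares the C7–C12 bond with the pyran. A pyran-held diene C8=C7–C12=C11 and an isopropenyl ketone C9=C10–C13(=O) hanging from C3 therefore contain both carbocycles.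
2. Retrosynthetic cuts, in order: enol ester O–acyl; the C15 and C17 carbonyls (from alkenes); C1–C16 and C13–C14 (alkylation and conjugate allylation of the enone C2(=O)–C1=C13, which is the 1,3-transposed form of a C13 ketone); C8–C9 and C10–C11 (Diels–Alder); C13–C10 (Grignard on a nitrile); C7–C12 (Pd diyne cyclisation); C1–C2 (nitrile anion on an epoxide); C11–C12 (alkyne homologation); C4–O5 (ether).
3. Forward: an ether-linked allylic alcohol is epoxidised; the epoxide carbon C3 receives the C12≡C11 alkyne and the C2–C1–C13 nitrile chain; the pyran closes as a 3,4-bis(methylene)oxane; one cycloaddition closes the cyclohexene and the seven-membered ring together; the C13 ketone is then moved to C2 and the two side chains are attached last.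
4. Stereochemistry: C3 from Sharpless epoxidation; C10 from C3 through the tether in the cycloaddition; C7 and C12 from exo hydrogenation of the bridgehead alkene; C13 from exo-face conjugate allylation; C1 from trans alkylation of an epimerisable centre; the E enol ester from sterically controlled enol acylation.

Key step: step 10

Assumption: in the bridged tricycle the enone carbons C1, C2 and C13 are attacked from the face that carries the C10 methyl group, away from the C7–C8–C9 bridge.
Naming remark: "tricycle" means the 6,6,10-trimethyl-5-oxa ring system defined in line 1, with the locants given there; TBSO = tert-butyldimethylsilyloxy.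

**Step 1**
Reactants: 1 2-methylbut-3-yn-2-ol; 2 ethyl 2-(bromomethyl)prop-2-enoate
Product: 3 ethyl 2-{[(2-methylbut-3-yn-2-yl)oxy]methyl}prop-2-enoate
Conditions: NaH, THF, 0 °C; then 2, 0 °C → rt
Reagents that add atoms: none
Why: Williamson ether synthesis on an activated allylic bromide (the sodium alkoxide displaces bromide directly or by conjugate addition–elimination, both giving the same ether); NaH removes the hydroxyl proton rather than the much less acidic alkyne proton, and no stereocentre is formed.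

**Step 2**
Reactants: 3 ethyl 2-{[(2-methylbut-3-yn-2-yl)oxy]methyl}prop-2-enoate
Product: 4 2-{[(2-methylbut-3-yn-2-yl)oxy]methyl}prop-2-en-1-ol
Conditions: i-Bu2AlH (2.5 equiv), CH2Cl2, −78 → 0 °C; aq. potassium sodium tartrate
Reagents that add atoms: none
Why: 1,2-reduction of the α,β-unsaturated ester by the aluminium hydride gives the allylic alcohol and leaves the terminal alkyne and the ether untouched; no stereocentre is formed.

**Step 3**
Reactants: 4 2-{[(2-methylbut-3-yn-2-yl)oxy]methyl}prop-2-en-1-ol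
Product: 5 [(2S)-2-{[(2-methylbut-3-yn-2-yl)oxy]methyl}oxiran-2-yl]methanol
Conditions: Ti(OiPr)4 (10 mol%), L-(+)-diisopropyl tartrate (12 mol%), t-BuOOH, 4 Å molecular sieves, CH2Cl2, −20 °C
Reagents that add atoms: tert-butyl hydroperoxide, CC(C)(C)OO
Why: catalytic Katsuki–Sharpless asymmetric epoxidation of a 2-substituted allylic alcohol; the titanium L-(+)-tartrate complex delivers oxygen to the alkene face that gives the (S)-epoxide (the same facial sense that turns 2-methylprop-2-en-1-ol into (S)-2-methylglycidol), and this carbon becomes C3 with the configuration of the target.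

**Step 4**
Reactants: 5 [(2S)-2-{[(2-methylbut-3-yn-2-yl)oxy]methyl}oxiran-2-yl]methanol
Product: 6 (2S)-2-{[(2-methylbut-3-yn-2-yl)oxy]methyl}oxirane-2-carbaldehyde
Conditions: TEMPO (10 mol%), PhI(OAc)2, CH2Cl2, rt
Reagents that add atoms: none
Why: oxoammonium (TEMPO) oxidation stops at the aldehyde under nearly neutral conditions that spare the epoxide; the α-carbon is quaternary, so the stereocentre cannot epimerise.

**Step 5**
Reactants: 6 (2S)-2-{[(2-methylbut-3-yn-2-yl)oxy]methyl}oxirane-2-carbaldehyde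
Product: 7 (2S)-2-ethynyl-2-{[(2-methylbut-3-yn-2-yl)oxy]methyl}oxirane
Conditions: dimethyl (1-diazo-2-oxopropyl)phosphonate, K2CO3, MeOH, 0 °C → rt
Reagents that add atoms: dimethyl (1-diazo-2-oxopropyl)phosphonate, CC(=O)C(=[N+]=[N-])P(=O)(OC)OC
Why: Seyferth–Gilbert homologation in its Ohira–Bestmann form converts the non-enolisable aldehyde into the terminal alkyne C12≡C11 under mild carbonate conditions that epoxides tolerate; C3 is not touched.

**Step 6**
Reactants: 7 (2S)-2-ethynyl-2-{[(2-methylbut-3-yn-2-yl)oxy]methyl}oxirane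
Product: 8 (4R)-4-hydroxy-4-{[(2-methylbut-3-yn-2-yl)oxy]methyl}hex-5-ynenitrile
Conditions: MeCN, n-BuLi (3.5 equiv each), THF, −78 °C; then 7, −78 → 0 °C; aq. NH4Cl at −20 °C
Reagents that add atoms: acetonitrile, CC#N
Why: SN2 opening of the terminal epoxide at its CH2 carbon (C2) by lithioacetonitrile installs C1 and C13; the C3–O bond is not broken, so the configuration is kept, and excess reagent is used because both alkyne C–H bonds are lithiated first.

**Step 7**
Reactants: 8 (4R)-4-hydroxy-4-{[(2-methylbut-3-yn-2-yl)oxy]methyl}hex-5-ynenitrile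
Product: 9 (4R)-4-TBSO-4-{[(2-methylbut-3-yn-2-yl)oxy]methyl}hex-5-ynenitrile
Conditions: TBSOTf, 2,6-lutidine, CH2Cl2, −78 → 0 °C
Reagents that add atoms: tert-butyldimethylsilyl trifluoromethanesulfonate, CC(C)(C)[Si](C)(C)OS(=O)(=O)C(F)(F)F
Why: a silyl triflate with 2,6-lutidine is the standard silylation of a hindered tertiary alcohol; the ether keeps the hydroxyl from adding to the nitrile or quenching the Grignard reagent later.

**Step 8**
Reactants: 9 (4R)-4-TBSO-4-{[(2-methylbut-3-yn-2-yl)oxy]methyl}hex-5-ynenitrile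
Product: 10 3-[(3R)-3-TBSO-6,6-dimethyl-4,5-dimethylideneoxan-3-yl]propanenitrile
Conditions: Pd2(dba)3·CHCl3 (2.5 mol%), P(o-tol)3 (10 mol%), AcOH (2 equiv), Et3SiH (5 equiv), toluene, rt
Reagents that add atoms: none
Why: palladium-catalysed reductive cyclisation of a 1,7-diyne; HPd(OAc), formed from zerovalent palladium and AcOH, hydropalladates one terminal alkyne, the vinylpalladium adds 6-exo-dig to the other (C7–C12 bond) and Et3SiH reduces the dienylpalladium to the 1,2-dimethylene ring, with no stereocentre formed.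

**Step 9**
Reactants: 10 3-[(3R)-3-TBSO-6,6-dimethyl-4,5-dimethylideneoxan-3-yl]propanenitrile
Product: 12 5-[(3R)-3-TBSO-6,6-dimethyl-4,5-dimethylideneoxan-3-yl]-2-methylpent-1-en-3-one, via bromomagnesium ketimide 11 (not isolated)
Conditions: isopropenylmagnesium bromide (3 equiv), CuBr·SMe2 (5 mol%), THF, 0 → 45 °C; then aq. NH4Cl, 0 °C, SiO2
Reagents that add atoms: isopropenylmagnesium bromide, CC(=C)[Mg]Br; water, O
Why: Grignard addition to a nitrile stops at the metalated ketimine, which mild aqueous work-up hydrolyses to the ketone, so the dienophile appears only after the organometallic is gone; the diene does not react with the Grignard reagent.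

**Step 10**
Reactants: 12 5-[(3R)-3-TBSO-6,6-dimethyl-4,5-dimethylideneoxan-3-yl]-2-methylpent-1-en-3-one
Product: 13 (3R,10S)-3-TBSO-tricyclic C13 ketone with bridgehead alkene C7=C12
Conditions: toluene (0.01 M), BHT (cat.), 180 °C, sealed base-washed tube
Reagents that add atoms: none
Why: A concerted, asynchronous [4+2] cycloaddition in which the pyran holds C8=C7–C12=C11 s-cis and the enone C9=C10, activated by the C13 carbonyl, bonds C9 to C8 and C10 to C11. The closest known reaction type is the type 2 intramolecular Diels–Alder reaction of 2-substituted dienes that carry an enone on a four-atom tether, which gives bridgehead-alkene bicyclo[4.3.1]decenones on heating. The cyclohexene C7–C8–C9–C10–C11–C12 closes by the [4+2] itself, and the seven-membered ring C3–C2–C1–C13–C10–C11–C12 closes in the bridged mode because the tether runs from the inner diene carbon C12 (through C3) to the substituted dienophile carbon C10, so C12 ends as a bridgehead alkene carbon. C10 is the only new stereocentre and is set by C3: the chain leaves C3 on one face of the planar diene, the dienophile can reach only that face with the C13 carbonyl folded over the diene and the methyl group outside, which gives 10S. The step needs regio-, facial and chemoselectivity: the tether length enforces the orientation that puts the quaternary C10 on C11, C3 fixes the face, high dilution with BHT holds back bimolecular cycloaddition and polymerisation, and the quaternary C3 and C6 exclude 1,5-hydrogen shifts of the diene.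

**Step 11**
Reactants: 13 (3R,10S)-3-TBSO-tricyclic C13 ketone with bridgehead alkene C7=C12
Product: 14 (3R,7R,10S,12S)-3-TBSO-tricyclic C13 ketone (saturated; H7 and H12 cis)
Conditions: H2 (1 atm), [Ir(cod)(PCy3)(py)]PF6 (10 mol%), CH2Cl2, rt
Reagents that add atoms: none
Why: homogeneous iridium-catalysed hydrogenation, suited to hindered tetrasubstituted alkenes, adds H2 syn to the strained bridgehead alkene from its only open (exo) face, opposite the C3–C2–C1–C13 bridge; this sets C12 (H outside the bicycle) and C7 (cis pyran fusion) together and avoids hydrogenolysis of the allylic C–O bonds.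

**Step 12**
Reactants: 14 (3R,7R,10S,12S)-3-TBSO-tricyclic C13 ketone (saturated; H7 and H12 cis)
Product: 15 (3R,7R,10S,12S)-3-TBSO-tricyclic enone (C13 ketone; C1=C2)
Conditions: IBX (3 equiv), DMSO–fluorobenzene 1:2, 75 °C
Reagents that add atoms: none
Why: IBX dehydrogenation of a ketone to its enone; C10 is quaternary, so only C1–C2 can be desaturated, and the ring alkene is necessarily cis.

**Step 13**
Reactants: 15 (3R,7R,10S,12S)-3-TBSO-tricyclic enone (C13 ketone; C1=C2)
Product: 16 (1S,2R,3R,7R,10S,12S)-1,2-epoxy-3-TBSO-tricyclic C13 ketone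
Conditions: 30% aq. H2O2, NaOH (0.3 equiv), MeOH, 0 °C
Reagents that add atoms: hydrogen peroxide, OO
Why: Weitz–Scheffer nucleophilic epoxidation of the enone, expected on the face away from the C7–C8–C9 bridge; both new centres are erased in steps 14 and 15, so the facial outcome is of no consequence.

**Step 14**
Reactants: 16 (1S,2R,3R,7R,10S,12S)-1,2-epoxy-3-TBSO-tricyclic C13 ketone
Product: 18 (2R,3R,7R,10S,12S)-3-TBSO-tricyclic allylic alcohol (C2 hydroxyl; C1=C13), via epoxy hydrazone 17 (not isolated)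
Conditions: N2H4·H2O (3 equiv), AcOH (cat.), MeOH, 0 °C → rt
Reagents that add atoms: none
Why: Wharton transposition; the hydrazone of the α,β-epoxy ketone opens the epoxide and loses N2, leaving hydrogen on C13, a C1=C13 double bond and the oxygen on C2, whose C–O bond is never broken.

**Step 15**
Reactants: 18 (2R,3R,7R,10S,12S)-3-TBSO-tricyclic allylic alcohol (C2 hydroxyl; C1=C13)
Product: 19 (3R,7R,10S,12S)-3-TBSO-tricyclic enone (C2 ketone; C1=C13)
Conditions: Dess–Martin periodinane, pyridine, CH2Cl2, rt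
Reagents that add atoms: none
Why: Dess–Martin oxidation of the secondary allylic alcohol gives the transposed enone and removes the temporary C2 stereocentre.

**Step 16**
Reactants: 19 (3R,7R,10S,12S)-3-TBSO-tricyclic enone (C2 ketone; C1=C13)
Product: 20 (3R,7R,10S,12S,13S)-13-allyl-3-TBSO-tricyclic C2 ketone
Conditions: CH2=CHCH2SiMe3 (2 equiv), TiCl4 (1.2 equiv), CH2Cl2, −78 °C
Reagents that add atoms: allyltrimethylsilane, C=CC[Si](C)(C)C
Why: Hosomi–Sakurai conjugate allylation (TiCl4-activated enone, allylsilane attacking through its γ-carbon) forms C13–C14; the allyl group should enter on the open face anti to the C7–C8–C9 bridge and syn to the C10 methyl, giving 13S.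

**Step 17**
Reactants: 20 (3R,7R,10S,12S,13S)-13-allyl-3-TBSO-tricyclic C2 ketone
Product: 21 (1S,3R,7R,10S,12S,13S)-13-allyl-1-(2-methylprop-2-enyl)-3-TBSO-tricyclic C2 ketone
Conditions: LiN(i-Pr)2, THF, −78 °C; CH2=C(CH3)CH2Br, DMPU, −78 → −30 °C
Reagents that add atoms: 3-bromo-2-methylprop-1-ene, C=C(C)CBr
Why: alkylation of the lithium enolate, which can form only towards C1 because C3 is quaternary; the allylic bromide should approach anti to the neighbouring C13 allyl group to give the trans (1S) product, and since C1 is epimerisable and trans is the expected thermodynamic isomer, base equilibration (DBU) would correct any cis material.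

**Step 18**
Reactants: 21 (1S,3R,7R,10S,12S,13S)-13-allyl-1-(2-methylprop-2-enyl)-3-TBSO-tricyclic C2 ketone
Product: 23 (1S,3R,7R,10S,12S,13S)-13-(2-oxoethyl)-1-(2-oxopropyl)-3-TBSO-tricyclic C2 ketone, via bis-ozonide 22 (not isolated)
Conditions: O3, CH2Cl2, −78 °C; then PPh3, −78 °C → rt
Reagents that add atoms: ozone, [O-][O+]=O
Why: ozonolysis with reductive work-up cleaves the monosubstituted and the 1,1-disubstituted alkene to the C15 aldehyde and the C17 methyl ketone in one operation; no other group is ozone-sensitive and no stereocentre is touched.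

**Step 19**
Reactants: 23 (1S,3R,7R,10S,12S,13S)-13-(2-oxoethyl)-1-(2-oxopropyl)-3-TBSO-tricyclic C2 ketone
Product: 24 (E)-2-[(1S,3R,7R,10S,12S,13S)-2-oxo-1-(2-oxopropyl)-3-TBSO-tricycl-13-yl]ethenyl 3-methylbut-2-enoate
Conditions: (Me2C=CHCO)2O (3 equiv), Et3N, DMAP (cat.), CH2Cl2, rt
Reagents that add atoms: 3-methylbut-2-enoic anhydride, CC(C)=CC(=O)OC(=O)C=C(C)C
Why: enol acylation of the aldehyde (amine-mediated enolisation and O-acylation by the DMAP-activated anhydride), which aldehydes undergo far more readily than ketones; the E isomer is expected because the bulky C13 substituent and the acyloxy group avoid a cis arrangement.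

**Step 20**
Reactants: 24 (E)-2-[(1S,3R,7R,10S,12S,13S)-2-oxo-1-(2-oxopropyl)-3-TBSO-tricycl-13-yl]ethenyl 3-methylbut-2-enoate
Product: 25 CNP0237201.2, (E)-2-[(1S,3R,7R,10S,12S,13S)-3-hydroxy-2-oxo-1-(2-oxopropyl)tricycl-13-yl]ethenyl 3-methylbut-2-enoate
Conditions: HF·pyridine, pyridine, THF, 0 °C → rt
Reagents that add atoms: none
Why: fluoride-driven cleavage of the tertiary silyl ether under buffered conditions mild enough for the enol ester, the enoate and the ketones; no stereocentre is affected.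

**Compound list**

1 | 2-methylbut-3-yn-2-ol | CC(C)(O)C#C | starting material
2 | ethyl 2-(bromomethyl)prop-2-enoate | C=C(CBr)C(=O)OCC | starting material
3 | ethyl 2-{[(2-methylbut-3-yn-2-yl)oxy]methyl}prop-2-enoate | C=C(COC(C)(C)C#C)C(=O)OCC | intermediate
4 | 2-{[(2-methylbut-3-yn-2-yl)oxy]methyl}prop-2-en-1-ol | C=C(CO)COC(C)(C)C#C | intermediate
5 | [(2S)-2-{[(2-methylbut-3-yn-2-yl)oxy]methyl}oxiran-2-yl]methanol | OC[C@@]1(COC(C)(C)C#C)CO1 | intermediate
6 | (2S)-2-{[(2-methylbut-3-yn-2-yl)oxy]methyl}oxirane-2-carbaldehyde | O=C[C@@]1(COC(C)(C)C#C)CO1 | intermediate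
7 | (2S)-2-ethynyl-2-{[(2-methylbut-3-yn-2-yl)oxy]methyl}oxirane | C#C[C@@]1(COC(C)(C)C#C)CO1 | intermediate
8 | (4R)-4-hydroxy-4-{[(2-methylbut-3-yn-2-yl)oxy]methyl}hex-5-ynenitrile | N#CCC[C@](O)(COC(C)(C)C#C)C#C | intermediate
9 | (4R)-4-TBSO-4-{[(2-methylbut-3-yn-2-yl)oxy]methyl}hex-5-ynenitrile | N#CCC[C@](O[Si](C)(C)C(C)(C)C)(COC(C)(C)C#C)C#C | intermediate
10 | 3-[(3R)-3-TBSO-6,6-dimethyl-4,5-dimethylideneoxan-3-yl]propanenitrile | N#CCC[C@]1(O[Si](C)(C)C(C)(C)C)COC(C)(C)C(=C)C1=C | intermediate
11 | bromomagnesium ketimide of 12 | C=C(C)C(=N[Mg]Br)CC[C@]1(O[Si](C)(C)C(C)(C)C)COC(C)(C)C(=C)C1=C | intermediate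
12 | 5-[(3R)-3-TBSO-6,6-dimethyl-4,5-dimethylideneoxan-3-yl]-2-methylpent-1-en-3-one | C=C(C)C(=O)CC[C@]1(O[Si](C)(C)C(C)(C)C)COC(C)(C)C(=C)C1=C | intermediate
13 | (3R,10S)-3-TBSO-tricyclic C13 ketone with bridgehead alkene C7=C12 | C1C[C@]2(O[Si](C)(C)C(C)(C)C)COC(C)(C)C3=C2C[C@](C)(CC3)C1=O | intermediate
14 | (3R,7R,10S,12S)-3-TBSO-tricyclic C13 ketone (saturated; H7 and H12 cis) | C1C[C@]2(O[Si](C)(C)C(C)(C)C)COC(C)(C)[C@@H]3CC[C@@](C)(C[C@@H]32)C1=O | intermediate
15 | (3R,7R,10S,12S)-3-TBSO-tricyclic enone (C13 ketone; C1=C2) | C1=C[C@]2(O[Si](C)(C)C(C)(C)C)COC(C)(C)[C@@H]3CC[C@@](C)(C[C@@H]32)C1=O | intermediate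
16 | (1S,2R,3R,7R,10S,12S)-1,2-epoxy-3-TBSO-tricyclic C13 ketone | O=C1[C@H]2O[C@H]2[C@]3(O[Si](C)(C)C(C)(C)C)COC(C)(C)[C@@H]4CC[C@@]1(C)C[C@H]34 | intermediate
17 | C13 hydrazone of 16 | NN=C1[C@H]2O[C@H]2[C@]3(O[Si](C)(C)C(C)(C)C)COC(C)(C)[C@@H]4CC[C@@]1(C)C[C@H]34 | intermediate
18 | (2R,3R,7R,10S,12S)-3-TBSO-tricyclic allylic alcohol (C2 hydroxyl; C1=C13) | C1=C[C@@H](O)[C@]2(O[Si](C)(C)C(C)(C)C)COC(C)(C)[C@@H]3CC[C@@]1(C)C[C@H]23 | intermediate
19 | (3R,7R,10S,12S)-3-TBSO-tricyclic enone (C2 ketone; C1=C13) | C1=CC(=O)[C@]2(O[Si](C)(C)C(C)(C)C)COC(C)(C)[C@@H]3CC[C@@]1(C)C[C@H]23 | intermediate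
20 | (3R,7R,10S,12S,13S)-13-allyl-3-TBSO-tricyclic C2 ketone | C1C(=O)[C@]2(O[Si](C)(C)C(C)(C)C)COC(C)(C)[C@@H]3CC[C@@](C)(C[C@@H]32)[C@H]1CC=C | intermediate
21 | (1S,3R,7R,10S,12S,13S)-13-allyl-1-(2-methylprop-2-enyl)-3-TBSO-tricyclic C2 ketone | C=C(C)C[C@@H]1C(=O)[C@]2(O[Si](C)(C)C(C)(C)C)COC(C)(C)[C@@H]3CC[C@@](C)(C[C@@H]32)[C@H]1CC=C | intermediate
22 | bis-ozonide of 21 (two 1,2,4-trioxolanes) | CC1(OCOO1)C[C@@H]2C(=O)[C@]3(O[Si](C)(C)C(C)(C)C)COC(C)(C)[C@@H]4CC[C@@](C)(C[C@@H]43)[C@H]2CC5OCOO5 | intermediate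
23 | (1S,3R,7R,10S,12S,13S)-13-(2-oxoethyl)-1-(2-oxopropyl)-3-TBSO-tricyclic C2 ketone | CC(=O)C[C@@H]1C(=O)[C@]2(O[Si](C)(C)C(C)(C)C)COC(C)(C)[C@@H]3CC[C@@](C)(C[C@@H]32)[C@H]1CC=O | intermediate
24 | (E)-2-[(1S,3R,7R,10S,12S,13S)-2-oxo-1-(2-oxopropyl)-3-TBSO-tricycl-13-yl]ethenyl 3-methylbut-2-enoate | CC(=O)C[C@@H]1C(=O)[C@]2(O[Si](C)(C)C(C)(C)C)COC(C)(C)[C@@H]3CC[C@@](C)(C[C@@H]32)[C@H]1/C=C/OC(=O)C=C(C)C | intermediate
25 | CNP0237201.2, (E)-2-[(1S,3R,7R,10S,12S,13S)-3-hydroxy-2-oxo-1-(2-oxopropyl)tricycl-13-yl]ethenyl 3-methylbut-2-enoate | CC(=O)C[C@@H]1C(=O)[C@]2(O)COC(C)(C)[C@@H]3CC[C@@](C)(C[C@@H]32)[C@H]1/C=C/OC(=O)C=C(C)C | target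

**Totals and risks**

Total: 20 steps. Longest linear sequence: 20 steps (1 and 2 to 25).

Step 10. The cyclisation may be outrun by bimolecular cycloaddition or polymerisation of the enone at the temperature it needs. The fallback sets out from 12 and returns at 13. HF·pyridine would remove the silyl group to give the hydroxy enone F1. With Et2AlCl (2 equiv, CH2Cl2, −78 °C → rt) its aluminium alkoxide holds the Lewis acid next to the C13 carbonyl, so the same cycloaddition should run at or below room temperature and give the hydroxy tricycle F2. TBSOTf and 2,6-lutidine at −78 °C would then return 13.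

Step 16. The allyl group may enter C13 from the face of the C7–C8–C9 bridge, so that the wrong C13 configuration is set. The fallback sets out from 19 and returns at 20. The C13 epimer F3 formed in that case would be inverted rather than discarded. Saegusa oxidation (LiN(i-Pr)2, Me3SiCl; then Pd(OAc)2, MeCN) would give the β-allyl enone F4. Conjugate reduction with [(Ph3P)CuH]6 would then deliver hydride to C13 from that same accessible face and give 20.

Step 19. Enolisation of the aldehyde may be unselective in geometry, may be followed by intramolecular aldol reaction with the C17 ketone, or the acyl group may deconjugate during transfer. The fallback sets out from 19 and returns at 24, and it builds the enol ester with fixed geometry.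
- Copper-catalysed conjugate addition of vinylmagnesium bromide (CuI cat., THF, −40 °C) would give the 13-vinyl ketone F5.
- Alkylation as in step 17 would give the 1-(2-methylprop-2-enyl)-13-vinyl ketone F6.
- Ozonolysis would give the C13 carbaldehyde F7, which already carries the 2-oxopropyl group.
- Takai-type olefination with Cl2CHB(pin), CrCl2 and LiI, selective for aldehydes over ketones, would give the (E)-alkenyl pinacolboronate F8.
- KHF2 would give the potassium (E)-alkenyltrifluoroborate F9.
- Copper-catalysed oxidative coupling of F9 with 3-methylbut-2-enoic acid (CuBr, DMAP, O2, 4 Å molecular sieves), which keeps the alkene geometry, would give 24.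

**Further compounds**

F1 | step 10 | 5-[(3R)-3-hydroxy-6,6-dimethyl-4,5-dimethylideneoxan-3-yl]-2-methylpent-1-en-3-one | C=C(C)C(=O)CC[C@]1(O)COC(C)(C)C(=C)C1=C
F2 | step 10 | (3R,10S)-3-hydroxy-tricyclic C13 ketone with bridgehead alkene C7=C12 | C1C[C@]2(O)COC(C)(C)C3=C2C[C@](C)(CC3)C1=O
F3 | step 16 | C13 epimer of 20 (allyl on the face of the C7–C8–C9 bridge) | C1C(=O)[C@]2(O[Si](C)(C)C(C)(C)C)COC(C)(C)[C@@H]3CC[C@@](C)(C[C@@H]32)[C@@H]1CC=C
F4 | step 16 | 13-allyl-3-TBSO-tricyclic enone (C2 ketone; C1=C13) | C1(CC=C)=CC(=O)[C@]2(O[Si](C)(C)C(C)(C)C)COC(C)(C)[C@@H]3CC[C@@]1(C)C[C@H]23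
F5 | step 19 | 13-vinyl-3-TBSO-tricyclic C2 ketone (vinyl on the face of the C10 methyl) | C1C(=O)[C@]2(O[Si](C)(C)C(C)(C)C)COC(C)(C)[C@@H]3CC[C@@](C)(C[C@@H]32)[C@H]1C=C
F6 | step 19 | 1-(2-methylprop-2-enyl)-13-vinyl-3-TBSO-tricyclic C2 ketone (1,13-trans) | C=C(C)C[C@@H]1C(=O)[C@]2(O[Si](C)(C)C(C)(C)C)COC(C)(C)[C@@H]3CC[C@@](C)(C[C@@H]32)[C@H]1C=C
F7 | step 19 | 13-formyl-1-(2-oxopropyl)-3-TBSO-tricyclic C2 ketone | CC(=O)C[C@@H]1C(=O)[C@]2(O[Si](C)(C)C(C)(C)C)COC(C)(C)[C@@H]3CC[C@@](C)(C[C@@H]32)[C@H]1C=O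
F8 | step 19 | (E)-alkenyl pinacolboronate at C13 (C14=C15–B) | CC(=O)C[C@@H]1C(=O)[C@]2(O[Si](C)(C)C(C)(C)C)COC(C)(C)[C@@H]3CC[C@@](C)(C[C@@H]32)[C@H]1/C=C/B4OC(C)(C)C(C)(C)O4
F9 | step 19 | potassium (E)-alkenyltrifluoroborate at C13 | CC(=O)C[C@@H]1C(=O)[C@]2(O[Si](C)(C)C(C)(C)C)COC(C)(C)[C@@H]3CC[C@@](C)(C[C@@H]32)[C@H]1/C=C/[B-](F)(F)F.[K+]
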